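**Retrosynthetic overview**

1. Numbering used here: C1 CH–O (next to C11 = CMe2), C2 CH–OAc, C3 CH–O, C4 C(Me), C5 CH (α to the C6 ketone), C7=C8(Me), C9 CH, C10 CH. Rings: cyclobutane C4–C5–C10–C9, cyclohexenone C5–C6–C7–C8–C9–C10, cycloheptane C1–C2–C3–C4–C9–C10–C11.
2. Endgame: esters ⇐ triol 18 ⇐ dihydroxylation of C2=C3 anti to C1–OH (17) ⇐ epoxide of the C1=C2 alkene of tricyclic dienone 14.
3. Key disconnection: C1–C11 and C4–C5 of 14 ⇒ bicyclic oxolane 12. The enabling feature is that C11 and C4, the two fully substituted carbons at which the new bonds end, are 1,4-related through the C9–C10 bond. One oxygen can therefore hold them as a cis-fused 2,2,5,5-tetrasubstituted oxolane (a masked pair of tertiary cations), with C1 (vinylsilane) and C5 (α′-carbon of the C6 enone, as silyl dienol ether) as the matching nucleophiles.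
4. 12 ⇐ cyclic ketal 7 ⇐ car-3-en-5-one: the carene cyclopropane bond C5–C11 is opened by the oxygen of a 2-acetyl group, which sets the cis C9/C10 fusion; C10 is bought with (+)-3-carene.
5. Ring order: cyclohexenone (from carene) → oxolane (temporary, removed in the key step) → cycloheptene and cyclobutane together in step 8.

Key step: step 8

Remark: both antipodes of the chiral ketone catalyst of step 9 are taken to be available, so that the face of C1=C2 on the C9 side can be chosen.

**Route**

Step 1
Reactants: 1 (+)-3-carene
Product: 2 (−)-car-3-en-5-one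
Conditions: Rh2(cap)4 (1 mol %), t-BuOOH (70 % aq), K2CO3, CH2Cl2, rt
Reagents that add atoms: tert-butyl hydroperoxide CC(C)(C)OO
Why: Allylic C–H oxidation (dirhodium caprolactamate/hydroperoxide) of the ring CH2 between the cyclopropane and the unsubstituted alkene carbon should give the β-methyl enone as the major regioisomer; no stereocentre is touched, C10 and C5 come from the chiral pool.

Step 2
Reactants: 2 (−)-car-3-en-5-one
Product: 3 5-(tert-butyldimethylsilyloxy)cara-2,4-diene
Conditions: TBSOTf, Et3N, CH2Cl2, 0 °C
Reagents that add atoms: tert-butyldimethylsilyl triflate CC(C)(C)[Si](C)(C)OS(=O)(=O)C(F)(F)F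
Why: Soft enolisation (silyl triflate/amine) of a 3-methylcyclohex-2-enone should give the thermodynamic endocyclic silyl dienol ether by γ-deprotonation at the ring CH2 (C9).

Step 3
Reactants: 3 5-(tert-butyldimethylsilyloxy)cara-2,4-diene; 4 trimethyl orthoacetate
Product: 5 2-(1,1-dimethoxyethyl)car-3-en-5-one (side chain trans to the cyclopropane)
Conditions: TMSOTf (10 mol %), CH2Cl2, −78 °C
Reagents that add atoms: trimethyl orthoacetate CC(OC)(OC)OC
Why: The vinylogous Mukaiyama reaction of a silyl dienol ether with the dioxocarbenium ion of an orthoester is γ-selective; attack anti to the cyclopropane should give the trans isomer, which does not matter because C9 is equilibrated in step 4.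

Step 4
Reactants: 5 2-(1,1-dimethoxyethyl)car-3-en-5-one
Product: 7 cis-fused bicyclic methyl ketal, via 2-acetylcar-3-en-5-one 6 (not isolated)
Conditions: TsOH·H2O (20 mol %), MeOH/H2O 20:1, 40 °C
Reagents that add atoms: water O; methanol CO
Why: Acid hydrolysis frees the acetyl group (6), whose C9 is α to a ketone and γ to the enone and should epimerise through the dienol; only the cis epimer can deliver the acetyl oxygen to C11 as the protonated cyclopropyl enone opens (homoconjugate, Cloke–Wilson-type ring opening), and methanol traps the oxocarbenium ion, so the mixture should funnel into the cis-fused ketal with C10 unchanged.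

Step 5
Reactants: 7 cis-fused bicyclic methyl ketal; 8 tributyl(propa-1,2-dienyl)stannane
Product: 9 cis-fused 1-methyl-1-(prop-2-ynyl)oxolane enone
Conditions: TMSOTf (10 mol %), CH2Cl2, −78 °C
Reagents that add atoms: tributyl(propa-1,2-dienyl)stannane C=C=C[Sn](CCCC)(CCCC)CCCC
Why: The Lewis acid generates the cyclic tertiary oxocarbenium ion and the allenylstannane adds by SE2′ from the convex face (oxocarbenium propargylation); the new centre at C4 is erased in step 8.

Step 6
Reactants: 9 cis-fused 1-methyl-1-(prop-2-ynyl)oxolane enone; 10 triethylsilane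
Product: 11 (Z)-vinylsilane
Conditions: [RuCl2(p-cymene)]2 (2 mol %), CH2Cl2, rt
Reagents that add atoms: triethylsilane CC[SiH](CC)CC
Why: Ruthenium-catalysed trans-hydrosilylation of a terminal alkyne should give the (Z)-β-vinylsilane, the geometry needed for ring closure with retention in step 8.

Step 7
Reactants: 11 (Z)-vinylsilane
Product: 12 cross-conjugated TBS dienol ether
Conditions: LiN(iPr)2, THF, −78 °C; TBSCl, HMPA
Reagents that add atoms: tert-butyldimethylsilyl chloride CC(C)(C)[Si](C)(C)Cl
Why: Kinetic α′-deprotonation of the cyclohexenone and O-silylation should give the cross-conjugated silyl dienol ether, nucleophilic only at C5.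

Step 8
Reactants: 12 cross-conjugated TBS dienol ether
Product: 14 tricyclic dienone, via cycloheptene silyl dienol ether 13 (not isolated)
Conditions: TMSOTf (1.3 equiv), 2,6-di-tert-butyl-4-methylpyridine (0.3 equiv), CH2Cl2, −78 to −30 °C; aq NaHCO3
Reagents that add atoms: none
Why: Proposed new method: TMSOTf silylates the bridging oxygen and the C11–O bond ionises (both C–O bonds are tertiary); the C11 cation is attacked at the silicon-bearing C1 of the (Z)-vinylsilane and loss of Et3Si+ from the β-silyl cation gives the cis-cycloheptene 13 with retention, after which the C4 silyl ether ionises and the C4 cation, held over C5 by the cis ring fusion, alkylates the silyl dienol ether at C5 and the C6 ketone returns by loss of the silyl group (the two closures may also occur in the reverse order). The closest known reaction types are the vinylsilane-terminated cation cyclisation for the first bond and the tert-alkylation of silyl enol ethers by tertiary cations (in nature the pinyl closure of the terpinyl cation) for the second, but a cyclobutane has not been closed this way. The seven-membered ring closes 7-endo (cation on alkene, ipso substitution at silicon) and the four-membered ring 4-exo (enol ether carbon on a tertiary cation). C9 and C10, set cis in step 4, place C4 and C11 on one face of the cyclohexene, so C4 and C5 can only form as the cis-bridged cage (methyl on C4 toward the enone bridge, hydrogen on C5 outward) and the C1=C2 alkene is cis. The step needs C–C capture to beat E1 loss from either cation, hydride shift, and capture of the β-silyl cation by the enol ether at C2 (a five-membered ring): C3 is a CH2 without oxygen (no semipinacol shift), the silyl group should leave faster than C2 is attacked, the ether 12 and the alkenes from E1 can return to the cations under the acid (substoichiometric hindered base), and only the two C–C closures should be irreversible at low temperature.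

Step 9
Reactants: 14 tricyclic dienone
Product: 15 C1–C2 epoxide
Conditions: chiral ketone catalyst (oxazolidinone-fused, for cis-alkenes, 30 mol %), KHSO5 (Oxone), K2CO3, MeCN/dimethoxymethane/aq buffer, 0 °C
Reagents that add atoms: potassium peroxymonosulfate [K+].[O-]S(=O)(=O)OO
Why: Shi-type dioxirane epoxidation should attack only the electron-rich isolated alkene; the cage is almost mirror-symmetric about the plane through C4, C10 and C11, so the catalyst antipode, not the substrate, places oxygen on the face toward C9.

Step 10
Reactants: 15 C1–C2 epoxide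
Product: 17 C1 allylic alcohol, via allylic trimethylsilyl ether 16 (not isolated)
Conditions: TMSOTf, DBU, toluene, −78 to 0 °C; then K2CO3, MeOH
Reagents that add atoms: none
Why: Silyl triflate/amidine epoxide-to-allylic-ether isomerisation: the only β-hydrogens are on C3, so the C2–O bond should break and C1 keeps its oxygen and configuration; methanolysis frees the alcohol.

Step 11
Reactants: 17 C1 allylic alcohol
Product: 18 C1,C2,C3-triol
Conditions: OsO4 (2 mol %), N-methylmorpholine N-oxide, acetone/H2O, 0 °C
Reagents that add atoms: N-methylmorpholine N-oxide C[N+]1([O-])CCOCC1; water O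
Why: Upjohn dihydroxylation of the cis-disubstituted C2=C3 alkene (the enone is inert) should occur anti to the allylic C1–OH (Kishi rule), giving the cis C2/C3 diol trans to O1.

Step 12
Reactants: 18 C1,C2,C3-triol; 19 acetic anhydride
Product: 20 C2 monoacetate
Conditions: Ac2O (1.05 equiv), 2,4,6-collidine, CH2Cl2, −40 °C
Reagents that add atoms: acetic anhydride CC(=O)OC(C)=O
Why: C1–OH and C3–OH are both neopentylic (next to C11 and C4), so the C2–OH should be acetylated first under kinetic conditions (selective acylation).

Step 13
Reactants: 20 C2 monoacetate; 21 angelic acid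
Product: 24 target triester (CNP0335415.1), via mixed anhydride 22 (not isolated), via C1 mono-angelate 23 (not isolated)
Conditions: 21, 2,4,6-trichlorobenzoyl chloride, Et3N, toluene, rt; then 20, DMAP, 40 °C
Reagents that add atoms: angelic acid C/C=C(/C)C(=O)O
Why: Yamaguchi esterification (mixed anhydride, DMAP) should acylate the two hindered alcohols without forming alkoxides, which limits acetyl migration and Z-to-E isomerisation of the angelate.

**Compound list**

Compounds 1–6 are named with carane locants; from 7 on, positions follow the numbering of the overview.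

1 | (+)-3-carene, (1S,6R)-3,7,7-trimethylbicyclo[4.1.0]hept-3-ene | CC1=CC[C@@H]2[C@H](C1)C2(C)C | starting material
2 | (−)-car-3-en-5-one (cyclopropane as in 1; ketone next to the cyclopropane CH, β-methyl enone) | CC1=CC(=O)[C@@H]2[C@H](C1)C2(C)C | intermediate
3 | 5-(tert-butyldimethylsilyloxy)cara-2,4-diene (linear silyl dienol ether of 2) | CC1=C[C@@H]2C(C)(C)[C@@H]2C(O[Si](C)(C)C(C)(C)C)=C1 | intermediate
4 | trimethyl orthoacetate | CC(OC)(OC)OC | starting material
5 | 2-(1,1-dimethoxyethyl)car-3-en-5-one, side chain trans to the cyclopropane | CC1=CC(=O)[C@@H]2[C@H]([C@@H]1C(C)(OC)OC)C2(C)C | intermediate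
6 | 2-acetylcar-3-en-5-one, C2 (= C9) epimers in equilibrium, centre left undefined | CC1=CC(=O)[C@@H]2[C@H](C1C(C)=O)C2(C)C | intermediate
7 | cis-fused bicyclic methyl ketal: cyclohex-2-enone (C6=O, C7=C8–Me, C5H2) fused at C9–C10 to an oxolane C9–C4(Me)(OMe)–O–C11(Me)2–C10; ketal carbon as anomer mixture, left undefined | CC1=CC(=O)C[C@@H]2[C@H]1C(C)(OC)OC2(C)C | intermediate
8 | tributyl(propa-1,2-dienyl)stannane | C=C=C[Sn](CCCC)(CCCC)CCCC | starting material
9 | cis-fused oxolane enone with C4(Me)(CH2C≡CH), propargyl on the convex face | CC1=CC(=O)C[C@@H]2[C@H]1[C@@](C)(CC#C)OC2(C)C | intermediate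
10 | triethylsilane | CC[SiH](CC)CC | starting material
11 | (Z)-vinylsilane: as 9 with C4–CH2–CH=CH–SiEt3 (Z) | CC1=CC(=O)C[C@@H]2[C@H]1[C@@](C)(C/C=C\[Si](CC)(CC)CC)OC2(C)C | intermediate
12 | cross-conjugated TBS dienol ether of 11 (C5=C6(OTBS)–C7=C8) | CC1=CC(O[Si](C)(C)C(C)(C)C)=C[C@@H]2[C@H]1[C@@](C)(C/C=C\[Si](CC)(CC)CC)OC2(C)C | intermediate
13 | cycloheptene silyl dienol ether: seven-membered ring C1=C2–C3H2–C4(Me)(OSiMe3)–C9–C10–C11(Me)2 cis-fused to the TBS dienol ether ring; C4 left undefined | C1=CCC(C)(O[Si](C)(C)C)[C@H]2C(C)=CC(O[Si](C)(C)C(C)(C)C)=C[C@H]2C1(C)C | intermediate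
14 | tricyclic dienone: target skeleton with C6=O, C7=C8(Me), C1=C2, C3H2, no oxygen on C1–C3 | C1=CC[C@@]2(C)[C@@H]3C(=O)C=C(C)[C@H]2[C@@H]3C1(C)C | intermediate
15 | C1–C2 epoxide of 14, oxygen on the face toward C9 | O1[C@@H]2[C@H]1C[C@@]3(C)[C@@H]4C(=O)C=C(C)[C@H]3[C@@H]4C2(C)C | intermediate
16 | C1 trimethylsilyl ether of 17 | C[Si](C)(C)O[C@@H]1C=C[C@@]2(C)[C@@H]3C(=O)C=C(C)[C@H]2[C@@H]3C1(C)C | intermediate
17 | C1 allylic alcohol with C2=C3 | O[C@@H]1C=C[C@@]2(C)[C@@H]3C(=O)C=C(C)[C@H]2[C@@H]3C1(C)C | intermediate
18 | C1,C2,C3-triol (O2 and O3 cis, O1 trans to both) | O[C@@H]1[C@@H](O)[C@@H](O)[C@@]2(C)[C@@H]3C(=O)C=C(C)[C@H]2[C@@H]3C1(C)C | intermediate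
19 | acetic anhydride | CC(=O)OC(C)=O | starting material
20 | C2 monoacetate of 18 | O[C@@H]1[C@@H](OC(C)=O)[C@@H](O)[C@@]2(C)[C@@H]3C(=O)C=C(C)[C@H]2[C@@H]3C1(C)C | intermediate
21 | angelic acid, (Z)-2-methylbut-2-enoic acid | C/C=C(/C)C(=O)O | starting material
22 | angelic 2,4,6-trichlorobenzoic mixed anhydride | C/C=C(/C)C(=O)OC(=O)c1c(Cl)cc(Cl)cc1Cl | intermediate
23 | C1 mono-angelate of 20 | C/C=C(/C)C(=O)O[C@@H]1[C@@H](OC(C)=O)[C@@H](O)[C@@]2(C)[C@@H]3C(=O)C=C(C)[C@H]2[C@@H]3C1(C)C | intermediate
24 | CNP0335415.1, 1,3-di-O-angeloyl-2-O-acetyl triester | C/C=C(/C)C(=O)O[C@@H]1[C@@H](OC(C)=O)[C@@H](OC(=O)/C(C)=C\C)[C@@]2(C)[C@@H]3C(=O)C=C(C)[C@H]2[C@@H]3C1(C)C | target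

**Step count and risks**

Total step count: 13. Longest linear sequence: 13 steps from (+)-3-carene; 4, 8, 10, 19 and 21 are commercial.

Steps most likely to fail:

1. Step 8 (Proposed new method). What may go wrong: proton loss from the tertiary cations faster than ring closure, return to the ether or to a cyclopropyl ketone as a resting state, or Lewis-acid reopening of the newly formed cyclobutane bond. Fallback, known reactions only, from 11 back to the route at 17, forming the two bonds in separate steps. Catalytic TMSOTf on the ketone 11 (no silyl enol ether present) would give only the vinylsilane-terminated cyclisation, and work-up would leave the bicyclic tertiary alcohol F1. Allylic oxidation of the only allylic CH2 of the new cycloheptene (SeO2/t-BuOOH, then Dess–Martin periodinane) would give the α-hydroxy enone F2. SmI2 (THF/MeOH, −78 °C) would cleave the α-hydroxyl to give the diketone F3. Double deprotonation with LiN(iPr)2 (C4–H of the new ketone and the α′-CH2 C5 are the only kinetically acidic positions) and oxidation of the bis-enolate with Cu(2-ethylhexanoate)2 (intramolecular oxidative enolate coupling, the ketone analogue of the cyclobutane-forming coupling of adipate dianions) would close C4–C5 to the tricyclic enedione F4. Amine-catalysed asymmetric epoxidation of the cycloheptenone (9-amino-9-deoxy-epi-quinine salt, H2O2; the β,β-disubstituted cyclohexenone should be inert) would give the epoxy ketone F5, and Wharton transposition (N2H4·H2O, AcOH, MeOH) would give 17.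

2. Step 4. What may go wrong: incomplete epimerisation at C9, or proton loss and aromatisation after ring opening instead of ketal formation. Fallback from 5 back to 7, separating the events. Hydrolysis of 5 (1 M HCl, THF) would give the acetyl enone 6 as an isolable epimer mixture. HBr in AcOH would open the cyclopropane by homoconjugate addition to the tertiary bromide F6, whose C9 epimers can be equilibrated with DBU. AgOTf and 2,6-lutidine in MeOH would then ionise the bromide so that the acetyl oxygen of the cis epimer closes the oxolane and methanol gives 7.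

3. Step 9. What may go wrong: poor facial selectivity in the epoxidation of an alkene whose two faces are nearly equivalent. Fallback from 14 back to 17 through a ketone reduction under reagent control. A Schenck ene reaction with singlet oxygen (O2, hν, tetraphenylporphyrin; then PPh3), in which oxygen must enter at C1 because the only allylic hydrogens are on C3, would give the allylic alcohol F7 as a C1 epimer mixture. MnO2 would give the cycloheptenone F8. TBSOTf/Et3N would mask the cyclohexenone as its exocyclic silyl dienol ether F9 (the new enone has no enolisable hydrogen). Corey–Bakshi–Shibata reduction (2-methyl-CBS-oxazaborolidine, catecholborane, −78 °C; tert-alkyl versus alkenyl) would set C1 in the silyl dienol ether alcohol F10, and HF·pyridine would return 17.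

Further compounds
F1 | step 8 | bicyclic cycloheptene tertiary alcohol (C4–OH, cyclohexenone intact, C4 undefined) | C1=CCC(C)(O)[C@H]2C(C)=CC(=O)C[C@H]2C1(C)C
F2 | step 8 | α-hydroxy enone (C3 ketone, C4–OH) | C1=CC(=O)C(C)(O)[C@H]2C(C)=CC(=O)C[C@H]2C1(C)C
F3 | step 8 | diketone with C4–H (C4 undefined) | C1=CC(=O)C(C)[C@H]2C(C)=CC(=O)C[C@H]2C1(C)C
F4 | step 8 | tricyclic enedione (C3 and C6 ketones, C1=C2) | C1=CC(=O)[C@@]2(C)[C@@H]3C(=O)C=C(C)[C@H]2[C@@H]3C1(C)C
F5 | step 8 | C1–C2 epoxy ketone of F4 | O1[C@@H]2[C@H]1C(=O)[C@@]3(C)[C@@H]4C(=O)C=C(C)[C@H]3[C@@H]4C2(C)C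
F6 | step 4 | 4-acetyl-5-(2-bromopropan-2-yl)-3-methylcyclohex-2-enone (C4 of the ring = C9, epimers) | CC1=CC(=O)C[C@@H](C(C)(C)Br)C1C(C)=O
F7 | step 9 | C1 allylic alcohol, epimer mixture | OC1C=C[C@@]2(C)[C@@H]3C(=O)C=C(C)[C@H]2[C@@H]3C1(C)C
F8 | step 9 | cycloheptenone (C1 ketone, C2=C3) | O=C1C=C[C@@]2(C)[C@@H]3C(=O)C=C(C)[C@H]2[C@@H]3C1(C)C
F9 | step 9 | F8 with the cyclohexenone masked as exocyclic TBS dienol ether | O=C1C=C[C@@]2(C)[C@@H]3C(O[Si](C)(C)C(C)(C)C)=CC(=C)[C@H]2[C@@H]3C1(C)C
F10 | step 9 | C1 alcohol of F9 | O[C@@H]1C=C[C@@]2(C)[C@@H]3C(O[Si](C)(C)C(C)(C)C)=CC(=C)[C@H]2[C@@H]3C1(C)C
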